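## The problem

Compound 27 is an achiral biflavonol: a 3,5-dihydroxy-7-methoxyflavone (half 1) and a 3,5,7-trihydroxyflavone (half 2) are joined by a diaryl ether from C4' of ring B of half 1 to the oxygen on C4' of ring B of half 2. There is no stereocenter, so every difficulty is regiochemical: nine ring oxygens must end as six free hydroxyls, two methyl ethers (O7 of half 1, O3' of half 2) and one ether bridge. The bridge is flanked by an oxygen on each ring (3'-OH in half 1, 3'-OMe in half 2). A late Ullmann or SNAr union of two finished halves would therefore be hindered and would need a protecting group on 3'-OH that differs from all others. The pyranone rings are opened at C2 by hydroxide, alkoxide or amines, and free flavonols are oxidised by air in base. The two aryl methyl ethers rule out a Lewis-acid dealkylation at the end, so benzyl ethers removed by a final hydrogenolysis are the natural protection. Rings A are phloroglucinol patterns that can be bought as acetophenones, so the open questions are how each pyranone C2 is joined to its ring B and how the two rings B are joined. Ring B of half 1 answers the second question: C1' carries the chromone, C3' a free hydroxyl, C4' the aryloxy oxygen, and C2', C5', C6' carry hydrogen. A 3-aryloxyfuran can supply C3'–C6' with its ring oxygen as the future 3'-OH, and a terminal alkyne on chromone C2 can supply C1' and C2'.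

## Retrosynthesis

**27 to 26.** The five O–benzyl bonds are cut last. Benzyl is chosen over methyl or acetal groups because hydrogenolysis leaves both aryl methyl ethers, the diaryl ether and the pyranones alone. Compound 26 is the pentabenzyl ether with only the 3'-hydroxyl of half 1 free; nothing is asked of the forward step beyond clean hydrogenolysis.

**26 to 24 and 12.** Ring B of half 1 is cut at C2'–C3' and C1'–C6', and the 3'-OH is traced back to a furan oxygen. This leads through oxanorbornadiene 25 to the 3-aryloxyfuran 24, which already carries all of half 2, and to the 2-ethynylchromone 12.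
- Against the neighbouring cut at the diaryl ether C–O bond, this one needs no separate protecting group for 3'-OH and avoids coupling two ortho-oxygenated partners.
- Both precursors are complete flavonoid halves made independently, so the step is fully convergent.
- The forward reaction must orient the cycloaddition "para" (aryloxy carbon opposite the chromone-bearing carbon) and open the bridge toward the aryloxy-stabilised cation.
- The alkyne is activated only through the pyranone and the aryloxy donor is attenuated by its para chromone. A purely thermal reaction is therefore not relied on; the step is planned with a catalytic oxophilic Lewis acid on the pyranone carbonyl.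

**12 to 9 and 10; 9 to 7.** The C2–alkyne bond is cut to the 2-iodochromone 9 and ethynyltrimethylsilane 10, by way of silylalkyne 11. The iodide comes from the 3-benzyloxychromone 7 through C2 zinc species 8. Building the pyranone around a pre-installed alkyne would expose the alkyne to the ring-forming conditions. In 7, C2–H is the only acidic vinylic position, because C3 is blocked by the benzyloxy group. The forward steps need a base mild enough to leave the carbonyl alone and an amine that does not add to C2.

**7 to 1.** The 3-O–benzyl bond is cut to 3-hydroxychromone 6. The C3–O bond is cut by way of epoxide 5 to chromone 4. The pyranone is cut at O1–C2 and C2–C3 by way of enaminone 3 to the mono-benzylated ketone 2, and 2 comes from the commercial ketone 1. Putting the 3-oxygen in after ring closure avoids an alpha-oxygenated acetophenone, which has no short regioselective preparation in this series. Ketone 1 already holds the 7-methoxy group, so no selective methylation is needed.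

**24 to 19 and 22.** The C2–C1' bond of half 2 is cut to the 3,5,7-tris(benzyloxy)chromone 19, used as its C2 zinc species 23, and the aryl bromide 22. The classical chalcone route would either expose the furan to the oxidants that make a flavonol, or require a fifth, orthogonal protecting group on 4'-OH and a copper etherification on the finished flavonol. The cross-coupling brings the furyl ether in after all oxidations are over, and uses the same C2 metalation as the other half.

**22 to 20 and 21.** The furan C3–O bond is cut to 4-bromo-2-methoxyphenol 20 and furan-3-ylboronic acid 21. An oxidative copper coupling with the boronic acid is chosen over an Ullmann reaction with a halofuran, because the aryl bromide of 20 must survive as the handle for the next step.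

**19 to 13.** The same four operations as for 7 lead back through 18, epoxide 17, chromone 16 and enaminone 15 to dibenzyl ketone 14 and 2,4,6-trihydroxyacetophenone 13.

## Roads not taken

Alternative 1: Ring B of half 2 is cut at C3'–C4' and C5'–C6'. The forward step is an inverse-demand Diels–Alder reaction of the pyrone ester A1 with the aryl ethynyl ether A2, followed by loss of the lactone bridge, giving the diaryl ether benzoate A3.
- Merits: the arene appears directly without an acid step. The nucleophilic terminal carbon of A2 should add to C6 of A1, as is usual for 5-carboxypyrones. The hindered ether is made early on small molecules, with an ester and an acetal as distinct handles.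
- Weak points: the 3-methoxy group raises the LUMO of A1 and sits on the carbon that must bond to the oxygenated alkyne carbon. A2 has to be made from a phenol through a dichlorovinyl ether and strong base, and is prone to hydration. After the key step neither flavonol exists, so two pyranone syntheses must be run one after the other on A3.
- Comparison: this key step is closer to precedent on simple substrates and would fail cheaply. The chosen plan sets against that its convergence (two finished halves joined one step before the end) and the fact that the free 3'-OH and the ether arise together.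

Alternative 2: Ring A of half 2 is cut at C4a–C5. The triketoester A4 is folded with Mg(OMe)2 by a Claisen closure of chain C6 onto the ester carbon, giving the 2',4',6'-trihydroxychalcone A5.
- Merits: it is biomimetic, ring A arrives with three free hydroxyls and no protecting groups, and a chalcone is the classical flavonoid precursor.
- Weak points: A4 needs acylation of a polyanion with a cinnamoyl donor that carries the whole diaryl ether. The aldol mode of closure and Michael addition to the cinnamoyl unit compete. Oxidative cyclisation of a chalcone oxygenated at C6' tends to give aurones under Algar–Flynn–Oyamada conditions. The route spends its key step on a ring that 13 supplies commercially, and the other half is still to be built.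
- Comparison: it is better only in protecting-group count for ring A. The chosen plan answers by buying ring A and spending its new chemistry on the ring that joins the halves.

Alternative 3: Ring C of half 1 is cut at O1–C8a and C4–C4a. The aryne released by CsF from the silyl triflate A6 is to be attacked by the enolate oxygen of the ketoester A7, and the aryl anion is to close onto the ester, giving the flavone A8.
- Merits: one step makes ring C and attaches ring A. The methoxy group next to the aryne directs the oxygen nucleophile to the distal carbon, which gives the 5,7-pattern. The approach is modular in ring A.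
- Weak points: ketoester enolates usually attack arynes through carbon and then insert into the C–C bond, so the O-arylation/acylation path is the less likely one. A8 has a 5-methoxy group that must be cleaved selectively, which is feasible only for half 1. For half 2 a 7-methyl ether could not be removed beside the 3'-methyl ether. A6 takes several steps to make.
- Comparison: it equals the chosen plan in convergence at ring C and is more modular. The chosen plan makes ring C from acetophenones by a standard condensation and keeps its one unproven step for the ring whose substitution pattern fits it exactly.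

Key step: step 14

Assumption: 1, 10, 13, 20 and 21 are bought; TMPZnCl·LiCl (TMP = 2,2,6,6-tetramethylpiperidin-1-yl) is used as a THF solution and dimethyldioxirane as an acetone solution; the racemic intermediates 5, 17 and 25 are drawn without stereodescriptors because the target has no stereocenter.

## Route

Step 1
Reactants: 1 1-(2,6-dihydroxy-4-methoxyphenyl)ethan-1-one
Product: 2 1-[2-(benzyloxy)-6-hydroxy-4-methoxyphenyl]ethan-1-one
Conditions: BnBr (1.05 equiv), K2CO3, acetone, reflux
Reagents that add atoms: benzyl bromide, BrCc1ccccc1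
Why: Williamson etherification; after the first benzylation the remaining hydroxyl is held in a hydrogen bond to the ketone and is much less nucleophilic, so the reaction should stop at the mono-ether.

Step 2
Reactants: 2 1-[2-(benzyloxy)-6-hydroxy-4-methoxyphenyl]ethan-1-one
Product: 4 5-(benzyloxy)-7-methoxy-4H-chromen-4-one, via enaminone 3 (not isolated)
Conditions: Me2NCH(OMe)2, PhMe, 100 °C; then conc. HCl, CH2Cl2, 40 °C
Reagents that add atoms: N,N-dimethylformamide dimethyl acetal, COC(OC)N(C)C
Why: Condensation of the methyl ketone with the formamide acetal gives the (E)-enaminone; acid then drives conjugate addition of the ortho hydroxyl and loss of dimethylamine (enaminone route to 2,3-unsubstituted chromones).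

Step 3
Reactants: 4 5-(benzyloxy)-7-methoxy-4H-chromen-4-one
Product: 6 5-(benzyloxy)-3-hydroxy-7-methoxy-4H-chromen-4-one, via 2,3-epoxychromanone 5 (not isolated)
Conditions: DMDO, acetone/CH2Cl2, 0 °C to rt; then p-TsOH·H2O (cat.), CH2Cl2, rt
Reagents that add atoms: dimethyldioxirane, CC1(C)OO1
Why: Electrophilic epoxidation of the enol-ether-like C2=C3 bond under neutral conditions; acid opens the epoxide at the acetal carbon C2 and loss of H3 gives the 3-hydroxychromone (epoxide-to-enol isomerisation).

Step 4
Reactants: 6 5-(benzyloxy)-3-hydroxy-7-methoxy-4H-chromen-4-one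
Product: 7 3,5-bis(benzyloxy)-7-methoxy-4H-chromen-4-one
Conditions: BnBr, K2CO3, DMF, rt
Reagents that add atoms: benzyl bromide, BrCc1ccccc1
Why: Williamson etherification of the acidic enolic 3-hydroxyl.

Step 5
Reactants: 7 3,5-bis(benzyloxy)-7-methoxy-4H-chromen-4-one
Product: 9 3,5-bis(benzyloxy)-2-iodo-7-methoxy-4H-chromen-4-one, via chromon-2-ylzinc chloride 8 (not isolated)
Conditions: TMPZnCl·LiCl, THF, 0 °C to rt; then I2, 0 °C
Reagents that add atoms: iodine, II
Why: Directed zincation of the pyranone with a hindered zinc amide, then iodinolysis of the C–Zn bond; C3 is blocked, so C2–H (alpha to the ring oxygen, beta to the carbonyl) is the only acidic vinylic hydrogen, and the zinc base tolerates the carbonyl.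

Step 6
Reactants: 9 3,5-bis(benzyloxy)-2-iodo-7-methoxy-4H-chromen-4-one; 10 ethynyltrimethylsilane
Product: 11 3,5-bis(benzyloxy)-7-methoxy-2-[(trimethylsilyl)ethynyl]-4H-chromen-4-one
Conditions: PdCl2(PPh3)2 (3 mol%), CuI (5 mol%), i-Pr2NEt, THF, rt
Reagents that add atoms: none
Why: Sonogashira coupling; the C2–I bond is a vinylogous acyl iodide and should add to zerovalent palladium at room temperature, and the hindered tertiary amine cannot substitute at C2.

Step 7
Reactants: 11 3,5-bis(benzyloxy)-7-methoxy-2-[(trimethylsilyl)ethynyl]-4H-chromen-4-one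
Product: 12 3,5-bis(benzyloxy)-2-ethynyl-7-methoxy-4H-chromen-4-one
Conditions: Bu4NF, AcOH, THF, −20 °C
Reagents that add atoms: none
Why: Fluoride-induced protodesilylation of the alkynylsilane; acetic acid buffers the medium so that neither the pyranone nor the conjugated alkyne meets a basic nucleophile.

Step 8
Reactants: 13 1-(2,4,6-trihydroxyphenyl)ethan-1-one
Product: 14 1-[2,4-bis(benzyloxy)-6-hydroxyphenyl]ethan-1-one
Conditions: BnBr (2.1 equiv), K2CO3, DMF, rt
Reagents that add atoms: benzyl bromide, BrCc1ccccc1
Why: Williamson etherification; two hydroxyls react and the one hydrogen-bonded to the ketone is left free for the ring closure.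

Step 9
Reactants: 14 1-[2,4-bis(benzyloxy)-6-hydroxyphenyl]ethan-1-one
Product: 16 5,7-bis(benzyloxy)-4H-chromen-4-one, via enaminone 15 (not isolated)
Conditions: Me2NCH(OMe)2, PhMe, 100 °C; then conc. HCl, CH2Cl2, 40 °C
Reagents that add atoms: N,N-dimethylformamide dimethyl acetal, COC(OC)N(C)C
Why: Enaminone formation and acid-promoted cyclisation with loss of dimethylamine, as in step 2.

Step 10
Reactants: 16 5,7-bis(benzyloxy)-4H-chromen-4-one
Product: 18 5,7-bis(benzyloxy)-3-hydroxy-4H-chromen-4-one, via 2,3-epoxychromanone 17 (not isolated)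
Conditions: DMDO, acetone/CH2Cl2, 0 °C to rt; then p-TsOH·H2O (cat.), CH2Cl2, rt
Reagents that add atoms: dimethyldioxirane, CC1(C)OO1
Why: Dioxirane epoxidation of C2=C3 and acid-catalysed epoxide-to-enol isomerisation, as in step 3.

Step 11
Reactants: 18 5,7-bis(benzyloxy)-3-hydroxy-4H-chromen-4-one
Product: 19 3,5,7-tris(benzyloxy)-4H-chromen-4-one
Conditions: BnBr, K2CO3, DMF, rt
Reagents that add atoms: benzyl bromide, BrCc1ccccc1
Why: Williamson etherification of the enolic 3-hydroxyl.

Step 12
Reactants: 20 4-bromo-2-methoxyphenol; 21 furan-3-ylboronic acid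
Product: 22 3-(4-bromo-2-methoxyphenoxy)furan
Conditions: Cu(OAc)2 (0.5 equiv), pyridine, 4 Å MS, CH2Cl2, O2 (1 atm), rt
Reagents that add atoms: none
Why: Chan–Lam oxidative coupling of a phenol with a heteroarylboronic acid at room temperature with oxygen as terminal oxidant; the aryl bromide is inert to copper under these conditions and is kept for step 13.

Step 13
Reactants: 19 3,5,7-tris(benzyloxy)-4H-chromen-4-one; 22 3-(4-bromo-2-methoxyphenoxy)furan
Product: 24 3,5,7-tris(benzyloxy)-2-[4-(furan-3-yloxy)-3-methoxyphenyl]-4H-chromen-4-one, via chromon-2-ylzinc chloride 23 (not isolated)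
Conditions: TMPZnCl·LiCl, THF, 0 °C to rt; then 22, Pd(OAc)2 (2 mol%), SPhos (4 mol%), 50 °C
Reagents that add atoms: none
Why: C2 zincation as in step 5, then Negishi coupling (oxidative addition of the aryl bromide to zerovalent palladium, transmetalation from zinc, reductive elimination); the chromone is used in slight excess over the amide base so that none is left to metalate the furan.

Step 14
Reactants: 24 3,5,7-tris(benzyloxy)-2-[4-(furan-3-yloxy)-3-methoxyphenyl]-4H-chromen-4-one; 12 3,5-bis(benzyloxy)-2-ethynyl-7-methoxy-4H-chromen-4-one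
Product: 26 3,5-bis(benzyloxy)-2-[3-hydroxy-4-[2-methoxy-4-[3,5,7-tris(benzyloxy)-4-oxo-4H-chromen-2-yl]phenoxy]phenyl]-7-methoxy-4H-chromen-4-one, via oxanorbornadiene 25 (not isolated)
Conditions: Sc(OTf)3 (10 mol%), 4 Å MS, CH2Cl2, 0 °C to rt; then CF3CO2H, 0 °C
Reagents that add atoms: none
Why: Proposed new method: Sc(OTf)3 binds the pyranone carbonyl of 12 (chelated by the peri benzyloxy oxygen) and turns the ethynylchromone into a vinylogous ynone–Lewis acid complex whose terminal alkyne carbon is the electrophilic end; furan C2 of 24, the most nucleophilic carbon (alpha to the ring oxygen and ortho to the aryloxy donor), bonds to that carbon and furan C5 to the internal alkyne carbon in an asynchronous (4+2) cycloaddition that gives oxanorbornadiene 25. The closest known reaction type is the Diels–Alder reaction of 3-alkoxyfurans with acetylenic esters and ketones followed by acid opening to ortho-alkoxyphenols, together with the Lewis-acid-promoted benzannulation of furans with propiolates; an alkyne activated only through a chromone has not been used as the dienophile, hence the label. Ring B closes by intermolecular (4+2) cycloaddition, which forms C2'–C3' and C1'–C6' together, and becomes aromatic when acid breaks the C6'–O bond of the bridge. That bond breaks, and not C3'–O, because the resulting cyclohexadienyl cation places charge on C4', where the aryloxy oxygen stabilises it, whereas the other mode would place charge on C1', which bears the electron-poor chromone; loss of the C3' proton then leaves the bridging oxygen as the free 3'-hydroxyl. The two bridgehead stereocenters of 25 form as a racemate and vanish on aromatisation, so no stereocontrol is needed. The selectivity required is regiochemical (orientation of the cycloaddition and direction of the bridge opening), and both are set by the same donor–acceptor pair, the 3-aryloxy group on the furan and the chromone on the alkyne. A catalytic amount of Lewis acid should suffice because it exchanges between the pyranone carbonyls, the molecular sieves keep out water that would hydrolyse the furyl enol ether, and benzyl and methyl ethers are inert to these acids at or below room temperature.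

Step 15
Reactants: 26 3,5-bis(benzyloxy)-2-[3-hydroxy-4-[2-methoxy-4-[3,5,7-tris(benzyloxy)-4-oxo-4H-chromen-2-yl]phenoxy]phenyl]-7-methoxy-4H-chromen-4-one
Product: 27 3,5-dihydroxy-2-[3-hydroxy-4-[2-methoxy-4-(3,5,7-trihydroxy-4-oxo-4H-chromen-2-yl)phenoxy]phenyl]-7-methoxy-4H-chromen-4-one
Conditions: H2 (1 atm), Pd/C (10%), THF/MeOH, rt
Reagents that add atoms: none
Why: Hydrogenolysis of five benzyl ethers over palladium on carbon; the aryl methyl ethers, the diaryl ether and the tetrasubstituted pyranone double bonds should not react at one atmosphere.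

## Compound list

1 | 1-(2,6-dihydroxy-4-methoxyphenyl)ethan-1-one | CC(=O)c1c(O)cc(OC)cc1O | starting material
2 | 1-[2-(benzyloxy)-6-hydroxy-4-methoxyphenyl]ethan-1-one | CC(=O)c1c(O)cc(OC)cc1OCc1ccccc1 | intermediate
3 | (E)-1-[2-(benzyloxy)-6-hydroxy-4-methoxyphenyl]-3-(dimethylamino)prop-2-en-1-one | CN(C)/C=C/C(=O)c1c(O)cc(OC)cc1OCc1ccccc1 | intermediate (not isolated)
4 | 5-(benzyloxy)-7-methoxy-4H-chromen-4-one | COc1cc(OCc2ccccc2)c2c(=O)ccoc2c1 | intermediate
5 | 5-(benzyloxy)-2,3-epoxy-7-methoxychroman-4-one (racemic, cis-fused) | COc1cc(OCc2ccccc2)c2C(=O)C3OC3Oc2c1 | intermediate (not isolated)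
6 | 5-(benzyloxy)-3-hydroxy-7-methoxy-4H-chromen-4-one | COc1cc(OCc2ccccc2)c2c(=O)c(O)coc2c1 | intermediate
7 | 3,5-bis(benzyloxy)-7-methoxy-4H-chromen-4-one | COc1cc(OCc2ccccc2)c2c(=O)c(OCc3ccccc3)coc2c1 | intermediate
8 | [3,5-bis(benzyloxy)-7-methoxy-4-oxo-4H-chromen-2-yl]zinc chloride | COc1cc(OCc2ccccc2)c2c(=O)c(OCc3ccccc3)c([Zn]Cl)oc2c1 | intermediate (not isolated)
9 | 3,5-bis(benzyloxy)-2-iodo-7-methoxy-4H-chromen-4-one | COc1cc(OCc2ccccc2)c2c(=O)c(OCc3ccccc3)c(I)oc2c1 | intermediate
10 | ethynyltrimethylsilane | C#C[Si](C)(C)C | starting material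
11 | 3,5-bis(benzyloxy)-7-methoxy-2-[(trimethylsilyl)ethynyl]-4H-chromen-4-one | COc1cc(OCc2ccccc2)c2c(=O)c(OCc3ccccc3)c(C#C[Si](C)(C)C)oc2c1 | intermediate
12 | 3,5-bis(benzyloxy)-2-ethynyl-7-methoxy-4H-chromen-4-one | COc1cc(OCc2ccccc2)c2c(=O)c(OCc3ccccc3)c(C#C)oc2c1 | intermediate
13 | 1-(2,4,6-trihydroxyphenyl)ethan-1-one | CC(=O)c1c(O)cc(O)cc1O | starting material
14 | 1-[2,4-bis(benzyloxy)-6-hydroxyphenyl]ethan-1-one | CC(=O)c1c(O)cc(OCc2ccccc2)cc1OCc1ccccc1 | intermediate
15 | (E)-1-[2,4-bis(benzyloxy)-6-hydroxyphenyl]-3-(dimethylamino)prop-2-en-1-one | CN(C)/C=C/C(=O)c1c(O)cc(OCc2ccccc2)cc1OCc1ccccc1 | intermediate (not isolated)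
16 | 5,7-bis(benzyloxy)-4H-chromen-4-one | O=c1ccoc2cc(OCc3ccccc3)cc(OCc3ccccc3)c12 | intermediate
17 | 5,7-bis(benzyloxy)-2,3-epoxychroman-4-one (racemic, cis-fused) | O=C1C2OC2Oc2cc(OCc3ccccc3)cc(OCc3ccccc3)c21 | intermediate (not isolated)
18 | 5,7-bis(benzyloxy)-3-hydroxy-4H-chromen-4-one | O=c1c(O)coc2cc(OCc3ccccc3)cc(OCc3ccccc3)c12 | intermediate
19 | 3,5,7-tris(benzyloxy)-4H-chromen-4-one | O=c1c(OCc2ccccc2)coc2cc(OCc3ccccc3)cc(OCc3ccccc3)c12 | intermediate
20 | 4-bromo-2-methoxyphenol | COc1cc(Br)ccc1O | starting material
21 | furan-3-ylboronic acid | OB(O)c1ccoc1 | starting material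
22 | 3-(4-bromo-2-methoxyphenoxy)furan | COc1cc(Br)ccc1Oc1ccoc1 | intermediate
23 | [3,5,7-tris(benzyloxy)-4-oxo-4H-chromen-2-yl]zinc chloride | O=c1c(OCc2ccccc2)c([Zn]Cl)oc2cc(OCc3ccccc3)cc(OCc3ccccc3)c12 | intermediate (not isolated)
24 | 3,5,7-tris(benzyloxy)-2-[4-(furan-3-yloxy)-3-methoxyphenyl]-4H-chromen-4-one | COc1cc(-c2oc3cc(OCc4ccccc4)cc(OCc4ccccc4)c3c(=O)c2OCc2ccccc2)ccc1Oc1ccoc1 | intermediate
25 | 3,5-bis(benzyloxy)-7-methoxy-2-[5-[2-methoxy-4-[3,5,7-tris(benzyloxy)-4-oxo-4H-chromen-2-yl]phenoxy]-7-oxabicyclo[2.2.1]hepta-2,5-dien-2-yl]-4H-chromen-4-one (racemic) | COc1cc(OCc2ccccc2)c2c(=O)c(OCc3ccccc3)c(C3=CC4OC3C=C4Oc3ccc(-c4oc5cc(OCc6ccccc6)cc(OCc6ccccc6)c5c(=O)c4OCc4ccccc4)cc3OC)oc2c1 | intermediate (not isolated)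
26 | 3,5-bis(benzyloxy)-2-[3-hydroxy-4-[2-methoxy-4-[3,5,7-tris(benzyloxy)-4-oxo-4H-chromen-2-yl]phenoxy]phenyl]-7-methoxy-4H-chromen-4-one | COc1cc(OCc2ccccc2)c2c(=O)c(OCc3ccccc3)c(-c3ccc(Oc4ccc(-c5oc6cc(OCc7ccccc7)cc(OCc7ccccc7)c6c(=O)c5OCc5ccccc5)cc4OC)c(O)c3)oc2c1 | intermediate
27 | 3,5-dihydroxy-2-[3-hydroxy-4-[2-methoxy-4-(3,5,7-trihydroxy-4-oxo-4H-chromen-2-yl)phenoxy]phenyl]-7-methoxy-4H-chromen-4-one | COc1cc(O)c2c(=O)c(O)c(-c3ccc(Oc4ccc(-c5oc6cc(O)cc(O)c6c(=O)c5O)cc4OC)c(O)c3)oc2c1 | target

## Step count and risks

Total: 15 steps. Longest linear sequence: 9 steps (steps 1–7, 14, 15).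

**Step 14 (key step).**
- What may go wrong: conjugate addition of furan C2 to the activated alkyne followed by re-aromatisation of the furan instead of ring closure; no reaction because the vinylogous activation is too weak and the aryloxy donor is attenuated by its para chromone; acid-induced hydrolysis or oligomerisation of the furyl enol ether. Chelation-assisted loss of the peri benzyl group would be harmless, since it is removed in step 15 anyway.
- Fallback (Ullmann ether synthesis): it sets out from 24 and from 7 and returns at 27.
  - Aqueous HCl in THF should hydrolyse the furyl enol ether of 24 to the phenol 3,5,7-tris(benzyloxy)-2-(4-hydroxy-3-methoxyphenyl)-4H-chromen-4-one F1.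
  - Zinc species 8, made from 7 as in step 5, should couple at the carbon–iodine bond of 2-(benzyloxy)-1-bromo-4-iodobenzene F2 (from commercial 2-bromo-5-iodophenol, benzyl bromide and K2CO3) under Negishi conditions (Pd(dba)2, tri(2-furyl)phosphine, THF, rt). This gives 3,5-bis(benzyloxy)-2-[3-(benzyloxy)-4-bromophenyl]-7-methoxy-4H-chromen-4-one F3.
  - Copper-catalysed etherification of F1 with F3 (CuI, picolinic acid, K3PO4, DMSO, 90 °C) should give the hexabenzyl ether 3,5-bis(benzyloxy)-2-[3-(benzyloxy)-4-[2-methoxy-4-[3,5,7-tris(benzyloxy)-4-oxo-4H-chromen-2-yl]phenoxy]phenyl]-7-methoxy-4H-chromen-4-one F4.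
  - Hydrogenolysis of F4 under the conditions of step 15 gives 27.

**Step 12.**
- What may go wrong: protodeboronation and homocoupling of the heteroarylboronic acid outrunning the slow O-arylation of an ortho-substituted phenol, and oxidative degradation of the electron-rich furan under copper and oxygen.
- Fallback (furan built from a butenolide): it sets out from 20 and returns at 22.
  - Addition–elimination of 20 to 4-bromofuran-2(5H)-one (K2CO3, MeCN, rt) should give 4-(4-bromo-2-methoxyphenoxy)furan-2(5H)-one F5.
  - Reduction of the lactone carbonyl with i-Bu2AlH (CH2Cl2, −78 °C) and dehydration of the lactol on mildly acidic work-up should give 22.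

**Step 5.**
- What may go wrong: incomplete or misdirected metalation (ring A C–H between two alkoxy groups, or attack of the amide at C2 with ring opening), and loss of the sensitive 2-iodide to nucleophiles on work-up.
- Fallback (polarity reversed at C2): it sets out from 7 and returns at 11.
  - O-Silylation of the carbonyl of 7 with t-BuMe2SiOTf makes C2 electrophilic. The copper acetylide formed from 10 (CuI, i-Pr2NEt, CH2Cl2, −40 °C) should add there to give racemic tert-butyl{[3,5-bis(benzyloxy)-7-methoxy-2-[(trimethylsilyl)ethynyl]-2H-chromen-4-yl]oxy}dimethylsilane F6.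
  - Dehydrogenation of this silyl enol ether with DDQ (dioxane, rt) should restore the pyranone and give 11.

**Step 13.**
- What may go wrong: slow transmetalation and reductive elimination at the hindered C2 between the ring oxygen and the 3-benzyloxy group, slow oxidative addition of the electron-rich aryl bromide, and zincation of the furan alpha position by leftover base.
- Fallback (coupling roles reversed): it sets out from 19 (through 23) and from 22 and returns at 24.
  - Iodinolysis of 23 should give 3,5,7-tris(benzyloxy)-2-iodo-4H-chromen-4-one F7.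
  - Miyaura borylation of 22 (B2pin2, Pd(dppf)Cl2, KOAc, dioxane, 80 °C) should give 2-[4-(furan-3-yloxy)-3-methoxyphenyl]-4,4,5,5-tetramethyl-1,3,2-dioxaborolane F8.
  - Suzuki–Miyaura coupling of F7 with F8 (Pd(PPh3)4, K3PO4, dioxane/H2O, 60 °C) should give 24.

## Further compounds

F1 | step 14 | 3,5,7-tris(benzyloxy)-2-(4-hydroxy-3-methoxyphenyl)-4H-chromen-4-one | COc1cc(-c2oc3cc(OCc4ccccc4)cc(OCc4ccccc4)c3c(=O)c2OCc2ccccc2)ccc1O
F2 | step 14 | 2-(benzyloxy)-1-bromo-4-iodobenzene | Brc1ccc(I)cc1OCc1ccccc1
F3 | step 14 | 3,5-bis(benzyloxy)-2-[3-(benzyloxy)-4-bromophenyl]-7-methoxy-4H-chromen-4-one | COc1cc(OCc2ccccc2)c2c(=O)c(OCc3ccccc3)c(-c3ccc(Br)c(OCc4ccccc4)c3)oc2c1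
F4 | step 14 | 3,5-bis(benzyloxy)-2-[3-(benzyloxy)-4-[2-methoxy-4-[3,5,7-tris(benzyloxy)-4-oxo-4H-chromen-2-yl]phenoxy]phenyl]-7-methoxy-4H-chromen-4-one | COc1cc(OCc2ccccc2)c2c(=O)c(OCc3ccccc3)c(-c3ccc(Oc4ccc(-c5oc6cc(OCc7ccccc7)cc(OCc7ccccc7)c6c(=O)c5OCc5ccccc5)cc4OC)c(OCc4ccccc4)c3)oc2c1
F5 | step 12 | 4-(4-bromo-2-methoxyphenoxy)furan-2(5H)-one | COc1cc(Br)ccc1OC1=CC(=O)OC1
F6 | step 5 | tert-butyl{[3,5-bis(benzyloxy)-7-methoxy-2-[(trimethylsilyl)ethynyl]-2H-chromen-4-yl]oxy}dimethylsilane (racemic) | COc1cc(OCc2ccccc2)c2c(c1)OC(C#C[Si](C)(C)C)C(OCc1ccccc1)=C2O[Si](C)(C)C(C)(C)C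
F7 | step 13 | 3,5,7-tris(benzyloxy)-2-iodo-4H-chromen-4-one | O=c1c(OCc2ccccc2)c(I)oc2cc(OCc3ccccc3)cc(OCc3ccccc3)c12
F8 | step 13 | 2-[4-(furan-3-yloxy)-3-methoxyphenyl]-4,4,5,5-tetramethyl-1,3,2-dioxaborolane | COc1cc(B2OC(C)(C)C(C)(C)O2)ccc1Oc1ccoc1
A1 | alternative 1 | methyl 3-methoxy-2-oxo-2H-pyran-5-carboxylate | COC(=O)C1=COC(=O)C(OC)=C1
A2 | alternative 1 | 2-[3-(benzyloxy)-4-(ethynyloxy)phenyl]-1,3-dioxolane | C#COc1ccc(C2OCCO2)cc1OCc1ccccc1
A3 | alternative 1 | methyl 4-[2-(benzyloxy)-4-(1,3-dioxolan-2-yl)phenoxy]-3-methoxybenzoate | COC(=O)c1ccc(Oc2ccc(C3OCCO3)cc2OCc2ccccc2)c(OC)c1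
A4 | alternative 2 | methyl (E)-9-[4-[2-(benzyloxy)-4-(1,3-dioxolan-2-yl)phenoxy]-3-methoxyphenyl]-3,5,7-trioxonon-8-enoate | COC(=O)CC(=O)CC(=O)CC(=O)/C=C/c1ccc(Oc2ccc(C3OCCO3)cc2OCc2ccccc2)c(OC)c1
A5 | alternative 2 | (E)-3-[4-[2-(benzyloxy)-4-(1,3-dioxolan-2-yl)phenoxy]-3-methoxyphenyl]-1-(2,4,6-trihydroxyphenyl)prop-2-en-1-one | O=C(/C=C/c1ccc(Oc2ccc(C3OCCO3)cc2OCc2ccccc2)c(OC)c1)c1c(O)cc(O)cc1O
A6 | alternative 3 | 2,4-dimethoxy-6-(trimethylsilyl)phenyl trifluoromethanesulfonate | COc1cc(OC)c(OS(=O)(=O)C(F)(F)F)c([Si](C)(C)C)c1
A7 | alternative 3 | methyl 2-(benzyloxy)-3-[3-(benzyloxy)-4-[4-(1,3-dioxolan-2-yl)-2-methoxyphenoxy]phenyl]-3-oxopropanoate | COC(=O)C(OCc1ccccc1)C(=O)c1ccc(Oc2ccc(C3OCCO3)cc2OC)c(OCc2ccccc2)c1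
A8 | alternative 3 | 3-(benzyloxy)-2-[3-(benzyloxy)-4-[4-(1,3-dioxolan-2-yl)-2-methoxyphenoxy]phenyl]-5,7-dimethoxy-4H-chromen-4-one | COc1cc(OC)c2c(=O)c(OCc3ccccc3)c(-c3ccc(Oc4ccc(C5OCCO5)cc4OC)c(OCc4ccccc4)c3)oc2c1
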